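**Assumption:** Artopetelin C has no stereocentre. The chroman C2 carries two methyl groups, and the 1,1-dimethylallyl and prenyl groups are achiral. "Single enantiomer" is therefore moot, and no step needs stereocontrol.

## Retrosynthetic overview
1. Target ⇒ global O-demethylation of trimethyl ether **17**, using a thiolate so the three alkenes survive.
2. **17** ⇒ Sonogashira coupling followed by 5-endo-dig oxacyclisation (benzofuran ring formed here) of o-iodophenol **16** with terminal alkyne **11**.
3. **16** (the reverse-prenyl is installed here) ⇒ BCl3 Claisen rearrangement of the prenyl ether of 2-iodo-3,5-dimethoxyphenol.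
4. **11** ⇒ hindered aryl triflate **8** ⇒ chroman **6** (the chroman ring is formed here by acid-catalysed hydroalkoxylation of a prenyl group) ⇒ 2,4-diprenylphloroglucinol **3** ⇒ phloroglucinol.
5. Order of ring formation: chroman (step 2), then benzofuran (step 10).

## Route

**Step 1**
Reactants: 1 phloroglucinol; 2 prenyl bromide
Product: 3 2,4-diprenylphloroglucinol
Conditions: 2 (2.1 equiv), NaOH (2.1 equiv), H2O, 0 °C→rt, N2; separate from the mono- and tri-prenyl products by chromatography
Reagents that add atoms: prenyl bromide, CC(C)=CCBr
Why: Phenoxide C-alkylation of phloroglucinol (SN2 at the allylic bromide) gives the symmetric 2,4-diprenyl compound, in which the central OH is flanked by both prenyl groups. No stereocentre forms.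

**Step 2**
Reactants: 3
Product: 4 2,2-dimethyl-6-(3-methylbut-2-enyl)chroman-5,7-diol
Conditions: CSA (10 mol %), CH2Cl2, 25 °C, stop at partial conversion
Reagents that add atoms: none
Why: Protonation of a prenyl alkene gives a tertiary cation, which an ortho OH traps in a 6-membered ring (intramolecular Markovnikov hydroalkoxylation). The less hindered outer OH is favoured over the central OH, which is flanked by the second prenyl group. The regioisomer from central-OH closure and any bis-chroman are removed by chromatography. C2 carries two methyls, so no stereocentre forms.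

**Step 3**
Reactants: 4; 5 methyl iodide
Product: 6 7-methoxy-2,2-dimethyl-6-(3-methylbut-2-enyl)chroman-5-ol
Conditions: 5 (1.0 equiv), K2CO3 (1.0 equiv), acetone, 25 °C
Reagents that add atoms: MeI, CI
Why: Williamson O-methylation. The 7-OH is flanked by prenyl and H, whereas the 5-OH also sits next to the peri C4–H2, so 7-O-methylation is favoured. This differentiates the two oxygens, and the methyl ether is also the final-stage protecting group.

**Step 4**
Reactants: 6; 7 triflic anhydride
Product: 8 aryl triflate (7-methoxy-2,2-dimethyl-6-prenylchroman-5-yl triflate)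
Conditions: 7, pyridine, CH2Cl2, 0 °C
Reagents that add atoms: Tf2O, O=S(=O)(OS(=O)(=O)C(F)(F)F)C(F)(F)F
Why: O-sulfonylation of the remaining phenol converts C5–O into a cross-coupling handle. Pyridine buffers TfOH so the prenyl group does not cyclise.

**Step 5**
Reactants: 8; 9 trimethylsilylacetylene
Product: 10 5-(trimethylsilylethynyl)-7-methoxy-2,2-dimethyl-6-prenylchroman
Conditions: 9, Pd(OAc)2, XPhos, CuI, Et3N, DMF, 90 °C
Reagents that add atoms: TMS-acetylene, C#C[Si](C)(C)C
Why: Sonogashira coupling. A bulky, electron-rich biaryl phosphine is needed for oxidative addition into this 2,6-dialkylaryl triflate.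

**Step 6**
Reactants: 10
Product: 11 5-ethynyl-7-methoxy-2,2-dimethyl-6-prenylchroman
Conditions: K2CO3, MeOH, 25 °C
Reagents that add atoms: none
Why: Base-mediated protodesilylation; the alkene and aryl ether are untouched.

**Step 7**
Reactants: 12 3,5-dimethoxyphenol; 13 N-iodosuccinimide
Product: 14 2-iodo-3,5-dimethoxyphenol
Conditions: 13 (1.0 equiv), CH2Cl2, 0 °C→rt
Reagents that add atoms: NIS, O=C1CCC(=O)N1I
Why: Electrophilic aromatic iodination at the position ortho to the phenol and ortho/para to both OMe groups. The 4-iodo isomer and diiodide are removed by chromatography. Iodination is done before the Claisen step so NIS never meets the vinyl group.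

**Step 8**
Reactants: 14; 2 prenyl bromide
Product: 15 1-iodo-2-(3-methylbut-2-enyloxy)-3,5-dimethoxybenzene
Conditions: 2 (1.2 equiv), K2CO3, acetone, reflux
Reagents that add atoms: prenyl bromide, CC(C)=CCBr
Why: Williamson O-prenylation of the phenol.

**Step 9**
Reactants: 15
Product: 16 2-(2-methylbut-3-en-2-yl)-6-iodo-3,5-dimethoxyphenol
Conditions: BCl3 (1.1 equiv), CH2Cl2, –78 °C, 30 min, then NaHCO3 quench
Reagents that add atoms: none
Why: Lewis-acid-accelerated [3,3] Claisen rearrangement of an aryl prenyl ether. It works at –78 °C and joins the ring carbon to the CMe2 terminus, giving the 1,1-dimethylallyl group. Only one ortho position is free, so the outcome is regiospecific. The low temperature avoids the thermal cyclisation of the product.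

**Step 10**
Reactants: 16; 11
Product: 17 2-(7-methoxy-2,2-dimethyl-6-prenylchroman-5-yl)-4,6-dimethoxy-7-(1,1-dimethylallyl)benzofuran
Conditions: PdCl2(PPh3)2 (5 mol %), CuI (10 mol %), Et3N, DMF, 80 °C, N2
Reagents that add atoms: none (11 is the coupling partner)
Why: Sonogashira coupling gives the o-alkynylphenol, which undergoes Cu-promoted 5-endo-dig oxa-cyclisation (phenol O adds to the aryl-bearing alkyne carbon) to form the 2-arylbenzofuran. The hindered neopentylic vinyl group is inert to Pd/Cu under these conditions.

**Step 11**
Reactants: 17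
Product: 18 Artopetelin C
Conditions: NaSEt (6 equiv), DMF, 110 °C, N2; quench with aq. NH4Cl
Reagents that add atoms: none
Why: Nucleophilic SN2 demethylation of the three aryl methyl ethers. It is non-acidic, so the tertiary-cation chemistry that would cyclise the prenyl and reverse-prenyl groups onto the neighbouring phenols is avoided. No stereocentre is involved.

## Compound list
1 | phloroglucinol | Oc1cc(O)cc(O)c1 | starting material
2 | prenyl bromide | CC(C)=CCBr | starting material / reagent
3 | 2,4-bis(3-methylbut-2-enyl)benzene-1,3,5-triol | CC(C)=CCc1c(O)cc(O)c(CC=C(C)C)c1O | intermediate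
4 | 2,2-dimethyl-6-(3-methylbut-2-enyl)chroman-5,7-diol | CC(C)=CCc1c(O)cc2OC(C)(C)CCc2c1O | intermediate
5 | methyl iodide | CI | reagent
6 | 7-methoxy-2,2-dimethyl-6-(3-methylbut-2-enyl)chroman-5-ol | CC(C)=CCc1c(OC)cc2OC(C)(C)CCc2c1O | intermediate
7 | trifluoromethanesulfonic anhydride | O=S(=O)(OS(=O)(=O)C(F)(F)F)C(F)(F)F | reagent
8 | 7-methoxy-2,2-dimethyl-6-prenylchroman-5-yl triflate | CC(C)=CCc1c(OC)cc2OC(C)(C)CCc2c1OS(=O)(=O)C(F)(F)F | intermediate
9 | trimethylsilylacetylene | C#C[Si](C)(C)C | reagent
10 | 5-(TMS-ethynyl)-7-methoxy-2,2-dimethyl-6-prenylchroman | CC(C)=CCc1c(OC)cc2OC(C)(C)CCc2c1C#C[Si](C)(C)C | intermediate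
11 | 5-ethynyl-7-methoxy-2,2-dimethyl-6-prenylchroman | CC(C)=CCc1c(OC)cc2OC(C)(C)CCc2c1C#C | intermediate
12 | 3,5-dimethoxyphenol | COc1cc(O)cc(OC)c1 | starting material
13 | N-iodosuccinimide | O=C1CCC(=O)N1I | reagent
14 | 2-iodo-3,5-dimethoxyphenol | COc1cc(OC)c(I)c(O)c1 | intermediate
15 | 1-iodo-3,5-dimethoxy-2-(prenyloxy)benzene | COc1cc(OC)c(I)c(OCC=C(C)C)c1 | intermediate
16 | 2-(1,1-dimethylallyl)-6-iodo-3,5-dimethoxyphenol | C=CC(C)(C)c1c(OC)cc(OC)c(I)c1O | intermediate
17 | trimethyl ether of Artopetelin C | C=CC(C)(C)c1c(OC)cc(OC)c2cc(-c3c(CC=C(C)C)c(OC)cc4c3CCC(C)(C)O4)oc12 | intermediate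
18 | Artopetelin C (achiral) | C=CC(C)(C)c1c(O)cc(O)c2cc(-c3c(CC=C(C)C)c(O)cc4c3CCC(C)(C)O4)oc12 | target

## Totals
- Total steps: 11.
- Longest linear sequence: 8 (steps 1→2→3→4→5→6→10→11).

## Three steps most likely to fail
1. **Step 2 (chroman closure)**
   - Risk: closure through the central OH, bis-cyclisation, or prenyl-cation oligomerisation of the electron-rich ring.
   - Fallback (different approach): make **6** regiospecifically. Convert phloroglucinol and 3,3-dimethylacrylic acid (BF3·OEt2) to 5,7-dihydroxy-2,2-dimethylchroman-4-one. Methylate the 7-OH selectively (the 5-OH is H-bonded to the ketone). Allylate the 5-OH, then Claisen to the only free ortho position (C6). Cross-metathesise the allyl group with 2-methyl-2-butene (Grubbs II) to give prenyl. Finally reduce C4=O to CH2 (Et3SiH, TFA).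
2. **Step 5 (Sonogashira on the 2,6-dialkylaryl triflate)**
   - Risk: very hindered, electron-rich triflate, so oxidative addition is slow.
   - Fallback (different approach): use iodophenol **16** with TMS-acetylene to make the 2-unsubstituted benzofuran, then do Pd-catalysed C2–H arylation with triflate **8** (Pd(OAc)2, PCy3, PivOH, K2CO3). Alternatively, make the B-ring boronate and couple it with a 2-bromobenzofuran by Suzuki coupling.
3. **Step 9 (BCl3 Claisen)**
   - Risk: BCl3 may ionise the prenyl ether, giving normal C-prenylation or demethylation instead of the reverse-prenyl product.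
   - Fallback (different approach): install the group by Ca(NTf2)2-catalysed Friedel–Crafts propargylation of the phenol with 2-methylbut-3-yn-2-ol, then Lindlar semihydrogenation of the alkyne to the 1,1-dimethylallyl group. The regiochemistry is not guaranteed and would have to be checked. Then resume from step 7 or 10.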